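All runs were computed for an exercise.

At early times a gas that starts undissolved looks like what holds the product back, and two chemists read the runs below in opposite ways.

| flask | substrate | gas phase | free catalyst | remark | time |
|---|---|---|---|---|---|
| ash | 0.87 M | 47 mM (held) | 0.74 mM | run made earlier |  |
| larch | 1.4 M | 47 mM (held) | 0.74 mM | run made earlier |  |
| elm | 0.62 M | 47 mM (held) | 1.1 mM | run made earlier |  |
| flask | 0.62 M | 47 mM (held) | 0.74 mM |  | 40 min |

| run | time / min | product / % |
|---|---|---|
| ash | 4.00 | 4.2 |
| ash | 6.00 | 6.7 |
| ash | 10.0 | 11.5 |
| ash | 20.0 | 16.8 |
| ash | 30.0 | 21.9 |
| ash | 50.0 | 26.0 |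
| larch | 8.00 | 8.4 |
| larch | 15.0 | 13.2 |
| larch | 25.0 | 17.0 |
| larch | 30.0 | 18.2 |
| larch | 40.0 | 22.3 |
| larch | 50.0 | 24.4 |
| elm | 10.0 | 13.9 |
| elm | 20.0 | 19.4 |
| elm | 30.0 | 24.4 |
| elm | 40.0 | 28.7 |
| elm | 50.0 | 29.6 |

(readings scatter by 0.5 percentage points)

- at the start none of the gas is dissolved
- the earlier runs were read with a standard deviation of 0.5 percentage points
- what may be going on: substrate + dissolved gas + free catalyst <-> free catalyst + product; gas phase <-> dissolved gas; 2 free catalyst -> spent catalyst

* how much product there is at 40 min, in percent of the substrate charged
* the change that raises the amount of product at 40 min, in percent of the substrate charged most ("none" if none brings more than 2 percentage points) (south-east / north-west / south / none)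
* amount of product at 40 min, in percent of the substrate charged, after north-west

- south-east: doubling the saturation concentration of gas phase, all else as stated
- north-west: doubling the amount of free catalyst, all else as stated
- south: doubling the transfer coefficient of the gas phase, all else as stated

The first holds a supply view, with gas transfer as the rate-limiting step, so that the flask should make as many moles of product as larch, whose 22.3% at 40.0 min would be 50.4% of the flask's smaller charge. The second holds a clock view, in which substrate goes pseudo-first-order while free catalyst dies in pairs, so that percentages carry across charges, and she points to ash and larch, which read 26.0% and 24.4% at 50.0 min although larch holds 1.61 times the substrate.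

Her tool, which I adopt, is the dose L, minus the logarithm of the fraction of substrate left, the time integral of the substrate's first-order rate coefficient. Dividing that coefficient by the fractional death rate of free catalyst removes time. If free catalyst dies in pairs it falls late on as the inverse of time, so ash between 20.0 min and 50.0 min reads Q = 0.128, the dose gained per e-fold of free catalyst lost. Extending ash's 20.0 min reading to 40 min with this Q gives my own 23.9% for the flask.

The forecast takes the clock side, “The fractional conversion curves nearly coincide across substrate levels”, and stands above my figure at 24.5% (22.5% to 26.5%), with 30.5% after north-west (27.5% to 34%) and south-east as the best change.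

The flask gives 25.6%, with 28.6% after north-west, and south-east is best, adding 20 percentage points. Free catalyst in the flask stands at 8.04% of its charge at 40.0 min, which is 2.52 e-folds, so Q gives 27.6% against the flask's 25.6%.

    substrate + dissolved gas + free catalyst ⇌ free catalyst + product (K = 891 L mol⁻¹, k = 22.3 L² mol⁻² s⁻¹)
    gas phase ⇌ dissolved gas, rate k2*(csat - [dissolved gas]) (kL = 0.0113 s⁻¹)
    2 free catalyst → spent catalyst (k = 3.22 L mol⁻¹ s⁻¹)

A neighbour flask with 2.5 M of substrate also ends at 8.04% free catalyst, so Q again gives 27.6%, and the supply view gives 12.5%. The neighbour flask computes to 18.1%, between the two and nearer the supply figure, with dissolved gas at 0.0377 M against the flask's 0.0445 M.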